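## Retrosynthetic overview
1. The C1–propenyl bond and C2–H are made last. An (E)-propenyl cuprate adds axially (1,4) to a cross-conjugated 2-aroyl-1,3-cyclohexadiene, and kinetic α-protonation follows. This sets C1 and C2 (cis) in one flask, and tris-debenzylation then unmasks the pyridone and the phenol.
2. The aryl ketone comes from a dienyl Weinreb amide and a 3-lithiopyridine. The pyridine ring is bought (2,4-dichloro-5-iodopyridine) and dressed by SNAr, C3 bromination and C5-selective Suzuki coupling.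
3. The Weinreb amide comes from the kinetic dienyl triflate of a trans-fused 4,7-dimethyloctalenone by aminocarbonylation. The CO carbon becomes the ketone carbon.
4. Key ring construction, with no Diels–Alder reaction: an acyclic 2,8-dienal derived from (S)-citronellal is folded by a tandem conjugate-ene/carbonyl-ene reaction. Ring B forms first (C4a–C8a bond) and ring A second (C2–C3 bond), in the same flask.
5. Stereochemical relay: C7 (chiral pool) → C4a/C8a (all-equatorial chair) → C1/C2 (face control by the rigid trans-decalin).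

Assumption: the SMILES is read literally as the (1S,2S,4aS,7S,8aR) isomer. It has a trans ring fusion and an equatorial C7 methyl, with H-1, H-2 and H-8a on one face, so the propenyl group is axial and cis to the pseudo-equatorial acyl group. Decalin atoms carry naphthalene numbers (C1 propenyl, C2 acyl, C3=C4 alkene, methyls on C4 and C7).

## Route

Step 1
Reactants: 1 (S)-citronellal [(3S)-3,7-dimethyloct-6-enal]
Product: 2 (2E,5S)-5,9-dimethyldeca-2,8-dienal
Conditions: Ph3P=CHCHO (1.2 equiv), toluene, 80 °C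
Reagents that add atoms: (triphenylphosphoranylidene)acetaldehyde, O=CC=P(c1ccccc1)(c1ccccc1)c1ccccc1
Why: Wittig olefination with the stabilised formyl ylide gives the (E)-enal selectively and leaves the remote stereocentre, the future C7, untouched.

Step 2
Reactants: 2 (2E,5S)-5,9-dimethyldeca-2,8-dienal
Product: 4 (2R,4aS,7S,8aR)-7-methyl-4-methylidenedecahydronaphthalen-2-ol, via cyclohexylacetaldehyde 3 (not isolated)
Conditions: Me2AlCl (2.2 equiv), CH2Cl2 (0.02 M), −78 → 23 °C; then 1 M HCl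
Reagents that add atoms: none
Why: Proposed new method: Me2AlCl activates the enal so that the nucleophilic trisubstituted alkene attacks the β-carbon in a chair-like type-one ene transition state with the methyl group, the enal chain and the emerging isopropenyl group all equatorial (this sets C8a and C4a relative to C7), the aluminium-bound aldehyde 3 then closes ring A by a type-two carbonyl-ene reaction of its isopropenyl group (axial alcohol expected, and the epimer converges in step 3), and irreversible loss of methane from the alcohol–Me2AlCl complex drains the reversible side equilibria (hetero-Diels–Alder adduct, cyclobutane) towards the alkoxide of 4; the closest known reaction types are the Me2AlCl-promoted sequential conjugate-ene/carbonyl-ene annulation of enals with alkenes and the Lewis-acid ene cyclisation of citronellal-derived alkylidene malonates.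

Step 3
Reactants: 4 (2R,4aS,7S,8aR)-7-methyl-4-methylidenedecahydronaphthalen-2-ol
Product: 6 (4aS,7S,8aR)-4,7-dimethyl-4a,5,6,7,8,8a-hexahydronaphthalen-2(1H)-one, via methylidene ketone 5 (not isolated)
Conditions: Dess–Martin periodinane (1.3 equiv), CH2Cl2, 0 → 23 °C; aqueous work-up; crude, DBU (0.2 equiv), CH2Cl2, 23 °C
Reagents that add atoms: none
Why: Dess–Martin oxidation erases the inconsequential carbinol centre and catalytic DBU moves the exocyclic β,γ-alkene into conjugation through the doubly activated C3 position (base-catalysed enone conjugation), under conditions too mild to deprotonate C4a, so the trans fusion is kept.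

Step 4
Reactants: 6 (4aS,7S,8aR)-4,7-dimethyl-4a,5,6,7,8,8a-hexahydronaphthalen-2(1H)-one
Product: 8 (4aS,7S,8aS)-4,7-dimethyl-4a,5,6,7,8,8a-hexahydronaphthalen-2-yl trifluoromethanesulfonate, via lithium dienolate 7 (not isolated)
Conditions: LiN(i-Pr)2 (1.1 equiv), THF, −78 °C; PhNTf2 (1.15 equiv), −78 → 0 °C
Reagents that add atoms: N-phenylbis(trifluoromethanesulfonimide), O=S(=O)(N(c1ccccc1)S(=O)(=O)C(F)(F)F)C(F)(F)F
Why: Kinetic deprotonation of a cyclohexenone with a hindered lithium amide takes the α′-CH2 (C1), and O-sulfonylation of the cross-conjugated dienolate (enol triflate formation) gives the 2-triflyloxy-1,3-diene without touching C4a or C8a (the 8a descriptor changes only through priority rules).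

Step 5
Reactants: 8 (4aS,7S,8aS)-4,7-dimethyl-4a,5,6,7,8,8a-hexahydronaphthalen-2-yl trifluoromethanesulfonate
Product: 9 (4aS,7S,8aR)-N-methoxy-N,4,7-trimethyl-4a,5,6,7,8,8a-hexahydronaphthalene-2-carboxamide
Conditions: Pd(OAc)2 (5 mol %), dppp (6 mol %), CO (1 atm), MeNH(OMe)·HCl (1.5 equiv), Et3N (4 equiv), DMF, 50 °C
Reagents that add atoms: carbon monoxide, [C-]#[O+]; N,O-dimethylhydroxylamine hydrochloride, CNOC.Cl
Why: Oxidative addition of zerovalent palladium into the alkenyl C–OTf bond, CO insertion and aminolysis (palladium-catalysed aminocarbonylation) install the future ketone carbon as a Weinreb amide well below the temperature at which cyclohexadiene hydrogen shifts begin.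

Step 6
Reactants: 10 2,4-dichloro-5-iodopyridine
Product: 11 2,4-bis(benzyloxy)-5-iodopyridine
Conditions: BnOH (2.4 equiv), NaH (2.5 equiv), 1,4-dioxane, 23 → 100 °C
Reagents that add atoms: benzyl alcohol, OCc1ccccc1
Why: Double nucleophilic aromatic substitution (SNAr) works because both chlorides sit ortho or para to the ring nitrogen, whereas the C5 iodide is meta and inert.

Step 7
Reactants: 11 2,4-bis(benzyloxy)-5-iodopyridine
Product: 12 2,4-bis(benzyloxy)-3-bromo-5-iodopyridine
Conditions: NBS (1.05 equiv), MeCN, 23 °C, dark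
Reagents that add atoms: N-bromosuccinimide, O=C1CCC(=O)N1Br
Why: Electrophilic aromatic bromination can only go to C3, the one free position activated by both alkoxy groups, and doing it before the electron-rich aryl ring is attached removes any competing site.

Step 8
Reactants: 12 2,4-bis(benzyloxy)-3-bromo-5-iodopyridine; 13 4-(benzyloxy)phenylboronic acid
Product: 14 2,4-bis(benzyloxy)-5-[4-(benzyloxy)phenyl]-3-bromopyridine
Conditions: Pd(PPh3)4 (3 mol %), Na2CO3 (2 M aq), DME, 70 °C
Reagents that add atoms: none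
Why: The Suzuki–Miyaura coupling is chemoselective because oxidative addition into the unhindered C5–iodine bond is much faster than into the C3–bromine bond, which is flanked by two benzyloxy groups.

Step 9
Reactants: 14 2,4-bis(benzyloxy)-5-[4-(benzyloxy)phenyl]-3-bromopyridine; 9 (4aS,7S,8aR)-N-methoxy-N,4,7-trimethyl-4a,5,6,7,8,8a-hexahydronaphthalene-2-carboxamide
Product: 17 [2,4-bis(benzyloxy)-5-[4-(benzyloxy)phenyl]pyridin-3-yl][(4aS,7S,8aR)-4,7-dimethyl-4a,5,6,7,8,8a-hexahydronaphthalen-2-yl]methanone, via aryllithium 15 (not isolated), via tetrahedral lithium adduct 16 (not isolated)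
Conditions: n-BuLi (1.05 equiv), THF, −78 °C, 15 min; 9 (0.9 equiv), −78 → −20 °C; AcOH
Reagents that add atoms: none
Why: Bromine–lithium exchange at −78 °C outruns benzylic deprotonation, the alkoxy-flanked aryllithium adds 1,2 to the amide, and the chelated tetrahedral adduct blocks over-addition until the quench (Weinreb ketone synthesis), with no stereocentre involved.

Step 10
Reactants: 17 [2,4-bis(benzyloxy)-5-[4-(benzyloxy)phenyl]pyridin-3-yl][(4aS,7S,8aR)-4,7-dimethyl-4a,5,6,7,8,8a-hexahydronaphthalen-2-yl]methanone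
Product: 19 [2,4-bis(benzyloxy)-5-[4-(benzyloxy)phenyl]pyridin-3-yl]{(1S,2S,4aS,7S,8aR)-4,7-dimethyl-1-[(E)-prop-1-enyl]-1,2,4a,5,6,7,8,8a-octahydronaphthalen-2-yl}methanone, via lithium dienolate 18 (not isolated)
Conditions: (E)-MeCH=CHBr (6 equiv), t-BuLi (12 equiv), Et2O, −78 °C; CuI (3 equiv), −40 °C; 17, Et2O–THF, −78 → −40 °C; AcOH in THF, −78 °C
Reagents that add atoms: (E)-1-bromoprop-1-ene, C/C=C/Br
Why: In this Gilman cuprate 1,4-addition only C1 is electrophilic (the C3=C4 alkene is cross-conjugated), the locked trans-fused ring enforces stereoelectronic axial attack anti to the axial H-8a and so sets C1 (S) with retention of the (E)-alkenyl geometry, A(1,3) strain keeps the propenyl group axial in the exocyclic dienolate so that kinetic ketonisation delivers the proton to the α-carbon from the opposite face and sets C2 (S) cis to C1, and α- rather than γ-protonation leaves the C3=C4 alkene in place.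

Step 11
Reactants: 19 [2,4-bis(benzyloxy)-5-[4-(benzyloxy)phenyl]pyridin-3-yl]{(1S,2S,4aS,7S,8aR)-4,7-dimethyl-1-[(E)-prop-1-enyl]-1,2,4a,5,6,7,8,8a-octahydronaphthalen-2-yl}methanone
Product: 20 3-{(1S,2S,4aS,7S,8aR)-4,7-dimethyl-1-[(E)-prop-1-enyl]-1,2,4a,5,6,7,8,8a-octahydronaphthalene-2-carbonyl}-4-hydroxy-5-(4-hydroxyphenyl)pyridin-2(1H)-one
Conditions: BCl3 (8 equiv), C6HMe5 (12 equiv), CH2Cl2, −78 °C; MeOH quench
Reagents that add atoms: none
Why: BCl3 cleaves aryl and pyridyl benzyl ethers at −78 °C (Lewis-acid ether cleavage, helped by chelation to the ketone at the two flanking positions) while pentamethylbenzene traps the benzyl cation by Friedel–Crafts alkylation, so neither alkene is attacked nor C2 enolised, and the freed 2-hydroxypyridine tautomerises to the 2-pyridone.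

## Compound list
1 | (S)-citronellal, (3S)-3,7-dimethyloct-6-enal | O=CC[C@@H](C)CCC=C(C)C | starting material
2 | (2E,5S)-5,9-dimethyldeca-2,8-dienal | O=C/C=C/C[C@@H](C)CCC=C(C)C | intermediate
3 | 2-[(1R,2S,5S)-5-methyl-2-(prop-1-en-2-yl)cyclohexyl]acetaldehyde (all-equatorial) | O=CC[C@H]1C[C@@H](C)CC[C@@H]1C(C)=C | intermediate
4 | (2R,4aS,7S,8aR)-7-methyl-4-methylidenedecahydronaphthalen-2-ol (trans-fused, axial OH) | C1[C@H]2C[C@@H](C)CC[C@@H]2C(=C)C[C@@H]1O | intermediate
5 | (4aS,7S,8aR)-7-methyl-4-methylideneoctahydronaphthalen-2(1H)-one | C1[C@H]2C[C@@H](C)CC[C@@H]2C(=C)CC1=O | intermediate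
6 | (4aS,7S,8aR)-4,7-dimethyl-4a,5,6,7,8,8a-hexahydronaphthalen-2(1H)-one | C1[C@H]2C[C@@H](C)CC[C@@H]2C(C)=CC1=O | intermediate
7 | lithium (4aS,7S,8aS)-4,7-dimethyl-4a,5,6,7,8,8a-hexahydronaphthalen-2-olate (cross-conjugated dienolate) | C=1[C@H]2C[C@@H](C)CC[C@@H]2C(C)=CC=1O[Li] | intermediate
8 | (4aS,7S,8aS)-4,7-dimethyl-4a,5,6,7,8,8a-hexahydronaphthalen-2-yl trifluoromethanesulfonate | C=1[C@H]2C[C@@H](C)CC[C@@H]2C(C)=CC=1OS(=O)(=O)C(F)(F)F | intermediate
9 | (4aS,7S,8aR)-N-methoxy-N,4,7-trimethyl-4a,5,6,7,8,8a-hexahydronaphthalene-2-carboxamide | C=1[C@H]2C[C@@H](C)CC[C@@H]2C(C)=CC=1C(=O)N(C)OC | intermediate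
10 | 2,4-dichloro-5-iodopyridine | Clc1cc(Cl)c(I)cn1 | starting material
11 | 2,4-bis(benzyloxy)-5-iodopyridine | Ic1cnc(OCc2ccccc2)cc1OCc1ccccc1 | intermediate
12 | 2,4-bis(benzyloxy)-3-bromo-5-iodopyridine | Ic1cnc(OCc2ccccc2)c(Br)c1OCc1ccccc1 | intermediate
13 | 4-(benzyloxy)phenylboronic acid | OB(O)c1ccc(OCc2ccccc2)cc1 | starting material
14 | 2,4-bis(benzyloxy)-5-[4-(benzyloxy)phenyl]-3-bromopyridine | Brc1c(OCc2ccccc2)c(-c2ccc(OCc3ccccc3)cc2)cnc1OCc1ccccc1 | intermediate
15 | 2,4-bis(benzyloxy)-5-[4-(benzyloxy)phenyl]pyridin-3-yllithium | [Li]c1c(OCc2ccccc2)c(-c2ccc(OCc3ccccc3)cc2)cnc1OCc1ccccc1 | intermediate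
16 | lithium alkoxide of the tetrahedral adduct of 15 with 9 (new carbinol-type centre undefined) | C=1[C@H]2C[C@@H](C)CC[C@@H]2C(C)=CC=1C(O[Li])(N(C)OC)c1c(OCc2ccccc2)c(-c2ccc(OCc3ccccc3)cc2)cnc1OCc1ccccc1 | intermediate
17 | [2,4-bis(benzyloxy)-5-[4-(benzyloxy)phenyl]pyridin-3-yl][(4aS,7S,8aR)-4,7-dimethyl-4a,5,6,7,8,8a-hexahydronaphthalen-2-yl]methanone | C=1[C@H]2C[C@@H](C)CC[C@@H]2C(C)=CC=1C(=O)c1c(OCc2ccccc2)c(-c2ccc(OCc3ccccc3)cc2)cnc1OCc1ccccc1 | intermediate
18 | lithium dienolate of 19 (exocyclic C2=C(OLi)Ar, axial C1 propenyl, enolate geometry undefined) | C/C=C/[C@H]1[C@H]2C[C@@H](C)CC[C@@H]2C(C)=CC1=C(O[Li])c1c(OCc2ccccc2)c(-c2ccc(OCc3ccccc3)cc2)cnc1OCc1ccccc1 | intermediate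
19 | [2,4-bis(benzyloxy)-5-[4-(benzyloxy)phenyl]pyridin-3-yl]{(1S,2S,4aS,7S,8aR)-4,7-dimethyl-1-[(E)-prop-1-enyl]-1,2,4a,5,6,7,8,8a-octahydronaphthalen-2-yl}methanone | C/C=C/[C@H]1[C@H]2C[C@@H](C)CC[C@@H]2C(C)=C[C@H]1C(=O)c1c(OCc2ccccc2)c(-c2ccc(OCc3ccccc3)cc2)cnc1OCc1ccccc1 | intermediate
20 | 3-{(1S,2S,4aS,7S,8aR)-4,7-dimethyl-1-[(E)-prop-1-enyl]-1,2,4a,5,6,7,8,8a-octahydronaphthalene-2-carbonyl}-4-hydroxy-5-(4-hydroxyphenyl)pyridin-2(1H)-one | C/C=C/[C@H]1[C@H]2C[C@@H](C)CC[C@@H]2C(C)=C[C@H]1C(=O)c1c(O)c(-c2ccc(O)cc2)c[nH]c1=O | target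

## Step count and risks
Total step count: 11. Longest linear sequence: 8 steps (steps 1–5 and 9–11, from 1). The pyridine branch runs through 6 steps (steps 6–11).

**Most likely to fail, first: step 2.** The enal is only mono-activated and is β-substituted. It may stop at the hetero-Diels–Alder adduct or drift into hydride shifts. The fallback sets out from 1 and comes back at 4. It splits the cascade and uses a doubly activated enophile.
- Knoevenagel condensation of 1 with dimethyl malonate (piperidinium acetate, CH2Cl2) gives dimethyl 2-[(3S)-3,7-dimethyloct-6-en-1-ylidene]propanedioate F1.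
- Its ZnBr2-mediated intramolecular ene reaction is a dependable trans-selective cyclisation and gives dimethyl 2-[(1S,2S,5S)-5-methyl-2-(prop-1-en-2-yl)cyclohexyl]propanedioate F2.
- Krapcho demethoxycarbonylation (LiCl, wet DMSO, 150 °C) gives methyl 2-[(1R,2S,5S)-5-methyl-2-(prop-1-en-2-yl)cyclohexyl]acetate F3.
- i-Bu2AlH (toluene, −78 °C) gives aldehyde 3, now isolated, and Me2AlCl closes it to 4 by the well-behaved type-two carbonyl-ene reaction alone.

**Second: step 10.** The alkenyl cuprate may be too sluggish for the α-substituted, hindered aroyl diene, or the protonation may be unselective. The fallback sets out from 9 and comes back at 19. It moves the conjugate addition to a far more electrophilic acceptor, ahead of fragment union.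
- i-Bu2AlH reduces 9 to (4aS,7S,8aR)-4,7-dimethyl-4a,5,6,7,8,8a-hexahydronaphthalene-2-carbaldehyde F6.
- The same cuprate with Me3SiCl adds from the same axial face to give the silyl dienol ether trimethyl({(1S,4aS,7S,8aS)-4,7-dimethyl-1-[(E)-prop-1-enyl]-4a,5,6,7,8,8a-hexahydronaphthalen-2(1H)-ylidene}methoxy)silane F7.
- Buffered protodesilylation (Bu4NF, AcOH, THF, −78 °C) from the face opposite the propenyl group gives (1S,2S,4aS,7S,8aR)-4,7-dimethyl-1-[(E)-prop-1-enyl]-1,2,4a,5,6,7,8,8a-octahydronaphthalene-2-carbaldehyde F8.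
- Aryllithium 15 adds at −78 °C to give [2,4-bis(benzyloxy)-5-[4-(benzyloxy)phenyl]pyridin-3-yl]{(1S,2S,4aS,7S,8aR)-4,7-dimethyl-1-[(E)-prop-1-enyl]-1,2,4a,5,6,7,8,8a-octahydronaphthalen-2-yl}methanol F9.
- Dess–Martin oxidation of this carbinol gives 19.

**Third: step 9.** The doubly ortho-substituted aryllithium may be too hindered for the amide, or may decompose on warming. The fallback sets out from 8 and 14 and comes back at 17. It makes the decalin the nucleophile and the pyridine the electrophile.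
- Aryllithium 15 from 14 is quenched with DMF to give 2,4-bis(benzyloxy)-5-[4-(benzyloxy)phenyl]pyridine-3-carbaldehyde F4.
- Nozaki–Hiyama–Kishi coupling of dienyl triflate 8 with this aldehyde (CrCl2, 1 mol % NiCl2, DMF, 23 °C) gives [2,4-bis(benzyloxy)-5-[4-(benzyloxy)phenyl]pyridin-3-yl][(4aS,7S,8aR)-4,7-dimethyl-4a,5,6,7,8,8a-hexahydronaphthalen-2-yl]methanol F5.
- MnO2 oxidises this doubly activated carbinol to 17.

## Further compounds
F1 | step 2 | dimethyl 2-[(3S)-3,7-dimethyloct-6-en-1-ylidene]propanedioate | COC(=O)C(=CC[C@@H](C)CCC=C(C)C)C(=O)OC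
F2 | step 2 | dimethyl 2-[(1S,2S,5S)-5-methyl-2-(prop-1-en-2-yl)cyclohexyl]propanedioate | COC(=O)C(C(=O)OC)[C@H]1C[C@@H](C)CC[C@@H]1C(C)=C
F3 | step 2 | methyl 2-[(1R,2S,5S)-5-methyl-2-(prop-1-en-2-yl)cyclohexyl]acetate | COC(=O)C[C@H]1C[C@@H](C)CC[C@@H]1C(C)=C
F4 | step 9 | 2,4-bis(benzyloxy)-5-[4-(benzyloxy)phenyl]pyridine-3-carbaldehyde | O=Cc1c(OCc2ccccc2)c(-c2ccc(OCc3ccccc3)cc2)cnc1OCc1ccccc1
F5 | step 9 | [2,4-bis(benzyloxy)-5-[4-(benzyloxy)phenyl]pyridin-3-yl][(4aS,7S,8aR)-4,7-dimethyl-4a,5,6,7,8,8a-hexahydronaphthalen-2-yl]methanol (carbinol epimers) | C=1[C@H]2C[C@@H](C)CC[C@@H]2C(C)=CC=1C(O)c1c(OCc2ccccc2)c(-c2ccc(OCc3ccccc3)cc2)cnc1OCc1ccccc1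
F6 | step 10 | (4aS,7S,8aR)-4,7-dimethyl-4a,5,6,7,8,8a-hexahydronaphthalene-2-carbaldehyde | C=1[C@H]2C[C@@H](C)CC[C@@H]2C(C)=CC=1C=O
F7 | step 10 | trimethyl({(1S,4aS,7S,8aS)-4,7-dimethyl-1-[(E)-prop-1-enyl]-4a,5,6,7,8,8a-hexahydronaphthalen-2(1H)-ylidene}methoxy)silane | C/C=C/[C@H]1[C@H]2C[C@@H](C)CC[C@@H]2C(C)=CC1=CO[Si](C)(C)C
F8 | step 10 | (1S,2S,4aS,7S,8aR)-4,7-dimethyl-1-[(E)-prop-1-enyl]-1,2,4a,5,6,7,8,8a-octahydronaphthalene-2-carbaldehyde | C/C=C/[C@H]1[C@H]2C[C@@H](C)CC[C@@H]2C(C)=C[C@H]1C=O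
F9 | step 10 | [2,4-bis(benzyloxy)-5-[4-(benzyloxy)phenyl]pyridin-3-yl]{(1S,2S,4aS,7S,8aR)-4,7-dimethyl-1-[(E)-prop-1-enyl]-1,2,4a,5,6,7,8,8a-octahydronaphthalen-2-yl}methanol (carbinol epimers) | C/C=C/[C@H]1[C@H]2C[C@@H](C)CC[C@@H]2C(C)=C[C@H]1C(O)c1c(OCc2ccccc2)c(-c2ccc(OCc3ccccc3)cc2)cnc1OCc1ccccc1
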